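## Structural features

- The target 20 is an 18-membered macrocyclic bis(bibenzyl) built from four benzene rings. Ring A (OMe-bearing) is joined to ring B through an ether oxygen, ring B to ring C through a CH2–CH2 bridge, ring C to ring D through a second ether oxygen, and ring D back to ring A through a second CH2–CH2 bridge.
- Ring A carries four substituents on four adjacent carbons, in the order OMe, O–ring B, bridge carbon, OH. Ring B is 1,3-linked and ring D is 1,4-linked. Ring C is 1,3,4-trisubstituted, with its OH para to the bridge and ortho to the ether oxygen.
- There is no stereocentre and no double bond in 20, so no stereochemical relationship between neighbouring centres has to be set. The only geometric element in the route is a transient alkene.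
- The fragile groups are the two free phenols. The ring A phenol stands para to OMe (a hydroquinone monoether) and is easily oxidised to a quinone, so both phenols should stay masked until the last step and oxidants should be avoided late.
- The real difficulties are closing the 18-membered ring without oligomerisation and assembling the crowded ring A, in particular the diaryl ether flanked by OMe and the bridge carbon.
- The key step exploits the B/C bridge. Its two aryl carbons (the ring B carbon meta to the ether oxygen, and the ring C carbon para to OH) have only C–H neighbours, so both can carry iodine and couple without steric hindrance with a two-carbon unit.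
- The ring C carbon in question is also the position para to the protected phenol oxygen, which is where electrophilic iodination is directed.

## Logic of the disconnections

**20 to 19.** No skeletal bond is cut. The two O–H groups are traced back to O–CH2Ph and the CH2–CH2 bridge between ring B and ring C to CH=CH. One hydrogenation undoes all three changes, the oxidisable phenols stay masked to the end, and an sp2 bridge is what a cross-coupling can deliver. The forward step must saturate a ring-bound alkene and cleave two benzyl ethers while leaving the diaryl ethers and OMe alone.

**19 to 15 and 16.** The two bonds from the CH=CH unit to ring B and to ring C are cut. This opens the 18-membered ring and removes both bridge carbons; it is the largest simplification in the route (one ring, two C–C bonds). Both aryl carbons are unhindered, and a symmetric C2 reagent makes it unnecessary to tell the two ends of 15 apart. The forward step must make the second coupling intramolecular.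

**15 to 14.** The CH2–CH2 bridge between ring D and ring A is traced back to CH=CH, which a carbonyl olefination can build. The forward reduction must leave two C–I bonds and two benzyl ethers untouched, which rules out catalytic hydrogenation and points to diimide.

**14 to 6 and 12 (through 13).** The CH=CH bond is cut, giving two halves of similar size and a convergent plan. The phosphorus is placed on the unhindered ring D benzylic carbon, and the hindered ring A carbon stays as the aldehyde. The forward step needs an ylide that adds to a 2,6-disubstituted benzaldehyde; its geometry does not matter.

**12 to 11 to 10.** The C–P bond and then the benzylic C–O bond are traced back to the aldehyde, so a single aldehyde group serves first as SNAr activator and then as olefination handle. The forward steps must not disturb the aryl iodide or the benzyl ether.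

**10 to 9, then 9 to 7 and 8.** The C–I bond on ring C is cut first, then the ring D carbon–oxygen bond of the C–O–D ether. The ether cut is next to a para aldehyde, so SNAr makes it from two simple compounds. The iodination must go para to the benzyloxy group and not para to the aryloxy group, relying on the benzyloxy oxygen being the stronger donor.

**6 to 4 and 5.** The ring A carbon–oxygen bond of the A–O–B ether is cut. The aldehyde ortho to fluorine activates this crowded position, and 5 brings the ring B iodine in its final place. The forward SNAr must succeed on an electron-rich ring and leave the C–I bond alone, so no copper or palladium is used.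

**4 to 2 (through 3), then 2 to 1.** The ring–CHO bond is cut at the carbon lying between F and the benzyloxy group, the most acidic position of 2. The O–benzyl bond is then cut to reach 1. The forward metalation must take the ring proton and not a benzylic proton of the protecting group.

## Other disconnections considered

**Alternative 1:** The cut lies inside ring A, between the OH-bearing carbon and the neighbouring CH carbon. Ring A is traced back to the four-membered ring of A1, a macrocyclic 4-methoxy-4-vinylcyclobutenone (racemic at its one quaternary carbon) with the D/A bridge on C2 and the ring B oxygen on C3.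

- Forward step: heating A1 in toluene should open the four-membered ring by a four-electron electrocyclic process, close the six-membered ring by six-electron electrocyclisation onto the ketene carbon, and tautomerise to A2. In A2 ring A appears with its free OH and ring C still carries a benzyl ether.
- In its favour: the contiguous pattern OH, bridge, O–ring B, OMe is written into the four-membered ring carbon by carbon. No SNAr at a deactivated position and no ortho-lithiation is needed. The step is unimolecular, needs no reagent or metal, and cannot oligomerise. It also frees the ring A phenol while the ring C phenol is still protected, a differentiation the chosen plan does not offer.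
- Against it: the step builds an arene, not the macrocycle. The 18-membered ring must already be closed in A1 by some other reaction, in the presence of an electrophilic, base-sensitive four-membered ring that excludes ylides and most organometallic reagents late in the sequence.
- Comparison: on structure, Alternative 1 is the better answer to the crowded ring A, and the chosen plan is the better answer to the large ring, which is the harder problem. On mechanism, the pericyclic cascade is at least as dependable as a double Stille coupling and is better on dilution. On step economy, the two are equal after the key step (one hydrogenolysis from A2, one hydrogenation from 19). Alternative 1 is longer before it, because both a macrocyclisation and the four-membered-ring chemistry are needed.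

**Alternative 2:** The cut is the ring C carbon–oxygen bond of the C–O–D ether, with the oxygen staying on ring D. The precursor is the open-chain bisphenol A3, in which ring C is a 2,6-dibromophenol, ring D a 2,6-dichlorophenol, and the ring A phenol an acetate.

- Forward step: Tl(NO3)3 in methanol should oxidise the dibromophenol. The ring D phenol oxygen attacks the brominated ortho carbon, and Zn then removes that bromine reductively and restores the arene, giving A4.
- In its favour: the ring is closed from two phenols at a heteroatom bond, without tin or palladium. A3 contains only one diaryl ether. Both CH2–CH2 bridges can be saturated by ordinary hydrogenation before any halogen is present, which is better than the chosen plan, where a diimide reduction is forced by the iodides.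
- Against it: it needs a stoichiometric amount of a toxic trivalent thallium salt. Three halogens foreign to the target must be introduced and removed. Ring A of A3 is an electron-rich arene protected against oxidation only by its acetate. The choice between the two phenols rests on a difference in oxidation potential and not on a bond that only one site has. The bond made is one that the chosen plan obtains by a routine SNAr on 8.
- Comparison: on structure the two are equal, since each closes the 18-membered ring in its key operation. On mechanism the chosen plan is better defined, because oxidative addition can only occur at the two C–I bonds. On step economy the chosen plan is shorter: A4 needs dehalogenation and acetate cleavage, 19 needs one hydrogenation.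

**Alternative 3:** The cut is the ring D carbon–oxygen bond of the C–O–D ether, traced back with a carbonyl group inserted to the 19-membered aryl ester A5 (ring D benzoate of the ring C phenol, other phenols as methoxymethyl ethers).

- Forward step: Ni(cod)2 with 3,4-bis(dicyclohexylphosphino)thiophene and K3PO4 should insert zerovalent nickel into the acyl carbon–oxygen bond, lose carbon monoxide, and form the aryl–oxygen bond by reductive elimination, giving A6.
- In its favour: the large ring is closed by lactonisation, one of the most dependable macrocyclisations, and on this point it is better than the double Stille coupling. The contraction is unimolecular and the route is free of tin.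
- Against it: decarbonylative ether formation is established for simple and heteroaryl esters. Transferring it to an electron-rich para-alkylbenzoate held in a macrocycle would need method development. It needs high temperature, carbon monoxide may stay bound to nickel, and aryloxide exchange between nickel centres could open the ring. A5 also needs a ring D carboxylic acid and more protecting-group changes.
- Comparison: on structure it targets a bond that SNAr makes easily in the chosen plan. On mechanism its ring closure is safer but its key bond formation is less well founded than a Stille coupling of aryl iodides. On step economy the two are equal after the key step (one acid treatment from A6, one hydrogenation from 19), and Alternative 3 is somewhat longer before it.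

Key step: step 10

Remark on the chemistry: the substitution patterns of 15, 19 and the starting materials were checked ring by ring against 20 and agree, so no structure needed changing. The olefination product 14 is assumed to be an E/Z mixture and is carried on as such, because step 9 removes the geometry.

## Route

Step 1
Reactants: 1 3-fluoro-4-methoxyphenol
Product: 2 4-(benzyloxy)-2-fluoro-1-methoxybenzene
Conditions: BnBr, K2CO3, acetone, reflux
Reagents that add atoms: benzyl bromide, BrCc1ccccc1
Why: Williamson ether synthesis on a phenoxide with a reactive benzylic bromide; the benzyl group is chosen because the final hydrogenation removes it without an extra step.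

Step 2
Reactants: 2 4-(benzyloxy)-2-fluoro-1-methoxybenzene
Product: 4 6-(benzyloxy)-2-fluoro-3-methoxybenzaldehyde, via aryllithium 3 (not isolated)
Conditions: LiN(i-Pr)2, THF, −78 °C; DMF, −78 to 0 °C; aq. NH4Cl
Reagents that add atoms: N,N-dimethylformamide, CN(C)C=O
Why: Directed ortho-metalation followed by formylation; the proton between F and the benzyloxy oxygen is acidified by both groups and is removed by the amide base at −78 °C, where the benzylic CH2 is not attacked and loss of LiF from 3 is slow.

Step 3
Reactants: 4 6-(benzyloxy)-2-fluoro-3-methoxybenzaldehyde; 5 3-iodophenol
Product: 6 6-(benzyloxy)-2-(3-iodophenoxy)-3-methoxybenzaldehyde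
Conditions: K2CO3, DMAc, 120 °C
Reagents that add atoms: none
Why: Nucleophilic aromatic substitution (addition–elimination) of fluoride ortho to the aldehyde by the phenoxide of 5; no transition metal is present, so the C–I bond is retained.

Step 4
Reactants: 7 2-(benzyloxy)phenol; 8 4-fluorobenzaldehyde
Product: 9 4-[2-(benzyloxy)phenoxy]benzaldehyde
Conditions: K2CO3, DMAc, 120 °C
Reagents that add atoms: none
Why: Nucleophilic aromatic substitution of a fluoride para to an aldehyde by a phenoxide, a standard diaryl ether synthesis.

Step 5
Reactants: 9 4-[2-(benzyloxy)phenoxy]benzaldehyde
Product: 10 4-[2-(benzyloxy)-5-iodophenoxy]benzaldehyde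
Conditions: NIS, TFA (cat.), MeCN, rt
Reagents that add atoms: N-iodosuccinimide, O=C1CCC(=O)N1I
Why: Electrophilic aromatic iodination; ring C is the only activated ring, and the benzyloxy oxygen is a stronger donor than the oxygen shared with the formyl-substituted ring D, so iodine should enter para to the benzyloxy group.

Step 6
Reactants: 10 4-[2-(benzyloxy)-5-iodophenoxy]benzaldehyde
Product: 11 {4-[2-(benzyloxy)-5-iodophenoxy]phenyl}methanol
Conditions: NaBH4, THF/MeOH, 0 °C
Reagents that add atoms: none
Why: Hydride reduction of an aryl aldehyde; aryl iodide and ethers are inert to NaBH4.

Step 7
Reactants: 11 {4-[2-(benzyloxy)-5-iodophenoxy]phenyl}methanol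
Product: 12 {4-[2-(benzyloxy)-5-iodophenoxy]benzyl}triphenylphosphonium bromide
Conditions: PPh3·HBr, MeCN, reflux
Reagents that add atoms: triphenylphosphine hydrobromide, [Br-].c1ccc(cc1)[PH+](c1ccccc1)c1ccccc1
Why: Direct conversion of a benzylic alcohol into a phosphonium salt; the para aryloxy group eases ionisation of the protonated alcohol, and the weakly acidic salt leaves the benzyl aryl ether intact.

Step 8
Reactants: 12 {4-[2-(benzyloxy)-5-iodophenoxy]benzyl}triphenylphosphonium bromide; 6 6-(benzyloxy)-2-(3-iodophenoxy)-3-methoxybenzaldehyde
Product: 14 1-(benzyloxy)-2-{2-[4-(2-(benzyloxy)-5-iodophenoxy)phenyl]ethenyl}-3-(3-iodophenoxy)-4-methoxybenzene (E/Z mixture), via phosphonium ylide 13 (not isolated)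
Conditions: KOt-Bu, THF, 0 °C; then 6, 0 °C to rt
Reagents that add atoms: none
Why: Wittig olefination with a semistabilised benzylic ylide, which adds even to 2,6-disubstituted benzaldehydes; both alkene isomers are acceptable because the next step saturates the bond.

Step 9
Reactants: 14 1-(benzyloxy)-2-{2-[4-(2-(benzyloxy)-5-iodophenoxy)phenyl]ethenyl}-3-(3-iodophenoxy)-4-methoxybenzene
Product: 15 1-(benzyloxy)-2-{2-[4-(2-(benzyloxy)-5-iodophenoxy)phenyl]ethyl}-3-(3-iodophenoxy)-4-methoxybenzene
Conditions: TsNHNH2 (excess, in portions), NaOAc, DME/H2O, reflux
Reagents that add atoms: none
Why: Diimide reduction, a concerted syn transfer of two hydrogens to the alkene; unlike hydrogenation over a metal it does not cleave aryl–iodine bonds or benzyl ethers.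

Step 10
Reactants: 15 1-(benzyloxy)-2-{2-[4-(2-(benzyloxy)-5-iodophenoxy)phenyl]ethyl}-3-(3-iodophenoxy)-4-methoxybenzene; 16 (E)-1,2-bis(tributylstannyl)ethene
Product: 19 macrocyclic (E)-stilbene bis(benzyl ether), via ring B styrylstannane 17 (not isolated), via ring C styrylstannane 18 (not isolated)
Conditions: Pd(PPh3)4 (20 mol %), CuI (40 mol %), DMF, 60 °C; 15 and 16 (1.0 equiv) added together by syringe pump over 12 h, final concentration 2 mM
Reagents that add atoms: none
Why: Zerovalent palladium adds oxidatively to one C–I bond of 15 (probably the less electron-rich ring B iodide first); transmetalation with one tin end of 16, helped by CuI, and reductive elimination give styrylstannane 17, or 18 if ring C reacts first. A second oxidative addition at the remaining C–I bond, transfer of the styryl group from tin to palladium within the same molecule, and reductive elimination form the second aryl–vinyl bond. The closest known reaction types are the Stille stitching macrocyclisation of diiodides with this distannane and the double Stille coupling of aryl iodides with it to give (E)-stilbenes. The 18-membered ring closes end to end by intramolecular transmetalation and C(sp2)–C(sp2) reductive elimination at divalent palladium. No stereocentre is formed; the E geometry of 16 is carried over with retention and is removed in step 11. The step needs the second coupling to be intramolecular rather than intermolecular, which one equivalent of 16 and slow joint addition into a dilute catalyst solution should secure; in the substrate, the ortho linkage at ring A and the two ether hinges fold the chain, and neither C–I carbon has an ortho substituent. Only the C–I bonds react, and either order of coupling leads to the same ring, so the two iodides need not be differentiated.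

Step 11
Reactants: 19 macrocyclic (E)-stilbene bis(benzyl ether)
Product: 20 CNP0179896.0 (target)
Conditions: H2 (1 atm), 10% Pd/C, THF/MeOH, rt
Reagents that add atoms: none
Why: Catalytic hydrogenation saturates the stilbene double bond and hydrogenolyses both benzyl aryl ethers in one operation; diaryl ethers and the methyl ether are stable under these conditions.

## Compound list

1 | 3-fluoro-4-methoxyphenol | COc1ccc(O)cc1F | starting material
2 | 4-(benzyloxy)-2-fluoro-1-methoxybenzene | COc1ccc(OCc2ccccc2)cc1F | intermediate
3 | [6-(benzyloxy)-2-fluoro-3-methoxyphenyl]lithium (aryllithium, not isolated) | COc1ccc(OCc2ccccc2)c([Li])c1F | intermediate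
4 | 6-(benzyloxy)-2-fluoro-3-methoxybenzaldehyde | COc1ccc(OCc2ccccc2)c(C=O)c1F | intermediate
5 | 3-iodophenol | Oc1cccc(I)c1 | starting material
6 | 6-(benzyloxy)-2-(3-iodophenoxy)-3-methoxybenzaldehyde | COc1ccc(OCc2ccccc2)c(C=O)c1Oc1cccc(I)c1 | intermediate
7 | 2-(benzyloxy)phenol | Oc1ccccc1OCc1ccccc1 | starting material
8 | 4-fluorobenzaldehyde | O=Cc1ccc(F)cc1 | starting material
9 | 4-[2-(benzyloxy)phenoxy]benzaldehyde | O=Cc1ccc(Oc2ccccc2OCc2ccccc2)cc1 | intermediate
10 | 4-[2-(benzyloxy)-5-iodophenoxy]benzaldehyde | O=Cc1ccc(Oc2cc(I)ccc2OCc2ccccc2)cc1 | intermediate
11 | {4-[2-(benzyloxy)-5-iodophenoxy]phenyl}methanol | OCc1ccc(Oc2cc(I)ccc2OCc2ccccc2)cc1 | intermediate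
12 | {4-[2-(benzyloxy)-5-iodophenoxy]benzyl}triphenylphosphonium bromide | [Br-].c1ccc(cc1)[P+](Cc1ccc(Oc2cc(I)ccc2OCc2ccccc2)cc1)(c1ccccc1)c1ccccc1 | intermediate
13 | {4-[2-(benzyloxy)-5-iodophenoxy]benzylidene}triphenylphosphorane (ylide, not isolated) | c1ccc(cc1)P(=Cc1ccc(Oc2cc(I)ccc2OCc2ccccc2)cc1)(c1ccccc1)c1ccccc1 | intermediate
14 | 1-(benzyloxy)-2-{2-[4-(2-(benzyloxy)-5-iodophenoxy)phenyl]ethenyl}-3-(3-iodophenoxy)-4-methoxybenzene, mixture of (E) and (Z) isomers | COc1ccc(OCc2ccccc2)c(C=Cc2ccc(cc2)Oc2cc(I)ccc2OCc2ccccc2)c1Oc1cccc(I)c1 | intermediate
15 | 1-(benzyloxy)-2-{2-[4-(2-(benzyloxy)-5-iodophenoxy)phenyl]ethyl}-3-(3-iodophenoxy)-4-methoxybenzene (open-chain diiodide) | COc1ccc(OCc2ccccc2)c(CCc2ccc(cc2)Oc2cc(I)ccc2OCc2ccccc2)c1Oc1cccc(I)c1 | intermediate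
16 | (E)-1,2-bis(tributylstannyl)ethene | CCCC[Sn](CCCC)(CCCC)/C=C/[Sn](CCCC)(CCCC)CCCC | starting material
17 | ring B styrylstannane: 15 with the ring B iodine replaced by (E)-CH=CH–SnBu3, ring C iodine retained (not isolated) | COc1ccc(OCc2ccccc2)c(CCc2ccc(cc2)Oc2cc(I)ccc2OCc2ccccc2)c1Oc1cccc(/C=C/[Sn](CCCC)(CCCC)CCCC)c1 | intermediate
18 | ring C styrylstannane: 15 with the ring C iodine replaced by (E)-CH=CH–SnBu3, ring B iodine retained (not isolated) | COc1ccc(OCc2ccccc2)c(CCc2ccc(cc2)Oc2cc(/C=C/[Sn](CCCC)(CCCC)CCCC)ccc2OCc2ccccc2)c1Oc1cccc(I)c1 | intermediate
19 | macrocyclic (E)-stilbene: the 18-membered ring of 20 with an (E)-CH=CH bridge between ring B and ring C and both phenols as benzyl ethers | COc1ccc(OCc3ccccc3)c2c1Oc1cccc(c1)/C=C/c1ccc(OCc3ccccc3)c(c1)Oc1ccc(cc1)CC2 | intermediate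
20 | CNP0179896.0: 18-membered bis(bibenzyl) with ring A (OMe, O–ring B, bridge, OH), 1,3-linked ring B, ring C (bridge, O–ring D, OH para to bridge) and 1,4-linked ring D; achiral | COc1ccc(O)c2c1Oc1cccc(c1)CCc1ccc(O)c(c1)Oc1ccc(cc1)CC2 | target

## Step count and least certain steps

Total step count: 11. Longest linear sequence: 8 steps (steps 4 to 11, from 7 and 8 to 20). The ring A branch (steps 1 to 3) joins at step 8.

**Step 10 (key step).** The most likely failure is that the mono-coupled intermediate meets a second molecule of 15 or 16 before it closes the ring, so that chain growth to oligomeric stilbenes or double capping by two stannanes overtakes cyclisation. Protodestannylation of the intermediate would also stop the sequence. Fallback: from 15, a twofold Stille coupling with tributyl(vinyl)stannane (Pd(PPh3)4, toluene, 100 °C) should give the divinyl compound 1-(benzyloxy)-2-{2-[4-(2-(benzyloxy)-5-ethenylphenoxy)phenyl]ethyl}-3-(3-ethenylphenoxy)-4-methoxybenzene F1. Ring-closing metathesis of F1 with the second-generation Grubbs catalyst in dilute toluene should then close the ring with loss of ethene and return to the route at 19. The (E)-isomer is expected under thermodynamic control, and any (Z)-isomer converges in step 11. This fallback delivers one bridge carbon to each ring and closes the ring at the central C=C bond.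

**Step 3.** The addition–elimination may be slow, because the fluorine-bearing carbon sits between OMe and CHO on an electron-rich ring and the phenoxide of 5 is a moderate, bulky nucleophile; long heating could degrade the aldehyde. Fallback: from 4, the alkoxide of 2-(methylsulfonyl)ethanol (NaH, DMF, 0 °C to rt), a small and strong oxygen nucleophile, should displace fluoride to give 6-(benzyloxy)-3-methoxy-2-[2-(methylsulfonyl)ethoxy]benzaldehyde F2. F2 loses methyl vinyl sulfone in the same flask to give 6-(benzyloxy)-2-hydroxy-3-methoxybenzaldehyde F3. Chan–Lam coupling of F3 with (3-iodophenyl)boronic acid (Cu(OAc)2, pyridine, 4 Å molecular sieves, CH2Cl2, air, rt) should tolerate the aryl iodide and returns to the route at 6.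

**Step 2.** Deprotonation could occur at the benzylic CH2 of the protecting group, followed by Wittig rearrangement, or 3 could lose LiF to an aryne if the temperature rises. Fallback: from 1, protection with chloromethyl methyl ether and i-Pr2NEt gives 2-fluoro-1-methoxy-4-(methoxymethoxy)benzene F4. Lithiation with n-BuLi in THF at −78 °C, now directed by both F and the acetal oxygen, and quenching with DMF give 2-fluoro-3-methoxy-6-(methoxymethoxy)benzaldehyde F5. HCl in MeOH frees 2-fluoro-6-hydroxy-3-methoxybenzaldehyde F6, and benzylation (BnBr, K2CO3, acetone) returns to the route at 4.

**Step 5.** Iodination could leak to the position para to the aryloxy oxygen if the two oxygen donors differ less than expected. Fallback: from 7, acetylation (Ac2O, pyridine) gives 2-(benzyloxy)phenyl acetate F7, in which the acetoxy group is a much weaker donor than benzyloxy. Iodination (NIS, TFA, MeCN) should then give 2-(benzyloxy)-5-iodophenyl acetate F8, and methanolysis (K2CO3, MeOH) gives 2-(benzyloxy)-5-iodophenol F9. SNAr of F9 with 8 (K2CO3, DMAc, 120 °C) returns to the route at 10.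

**Step 9.** Saturation may stay incomplete, because diimide disproportionates faster than it adds to a conjugated, ortho-substituted diarylethene. Fallback: from 14, the saturation is postponed. The Stille stitching of step 10 is run on 14 (the (Z)-isomer is the one expected to fold for ring closure) with 16, to give the macrocyclic diene F10. F10 has the (E)-CH=CH bridge between ring B and ring C and a CH=CH bridge between ring D and ring A. Hydrogenation over 10% Pd/C then saturates both alkenes and cleaves both benzyl ethers, returning to the route at 20.

## Further compounds

F1 | step 10 | 1-(benzyloxy)-2-{2-[4-(2-(benzyloxy)-5-ethenylphenoxy)phenyl]ethyl}-3-(3-ethenylphenoxy)-4-methoxybenzene | COc1ccc(OCc2ccccc2)c(CCc2ccc(cc2)Oc2cc(C=C)ccc2OCc2ccccc2)c1Oc1cccc(C=C)c1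
F2 | step 3 | 6-(benzyloxy)-3-methoxy-2-[2-(methylsulfonyl)ethoxy]benzaldehyde | COc1ccc(OCc2ccccc2)c(C=O)c1OCCS(C)(=O)=O
F3 | step 3 | 6-(benzyloxy)-2-hydroxy-3-methoxybenzaldehyde | COc1ccc(OCc2ccccc2)c(C=O)c1O
F4 | step 2 | 2-fluoro-1-methoxy-4-(methoxymethoxy)benzene | COCOc1ccc(OC)c(F)c1
F5 | step 2 | 2-fluoro-3-methoxy-6-(methoxymethoxy)benzaldehyde | COCOc1ccc(OC)c(F)c1C=O
F6 | step 2 | 2-fluoro-6-hydroxy-3-methoxybenzaldehyde | COc1ccc(O)c(C=O)c1F
F7 | step 5 | 2-(benzyloxy)phenyl acetate | CC(=O)Oc1ccccc1OCc1ccccc1
F8 | step 5 | 2-(benzyloxy)-5-iodophenyl acetate | CC(=O)Oc1cc(I)ccc1OCc1ccccc1
F9 | step 5 | 2-(benzyloxy)-5-iodophenol | Oc1cc(I)ccc1OCc1ccccc1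
F10 | step 9 | macrocyclic diene: 19 with CH=CH in place of the CH2–CH2 bridge between ring D and ring A (geometry of that alkene not defined) | COc1ccc(OCc3ccccc3)c2c1Oc1cccc(c1)/C=C/c1ccc(OCc3ccccc3)c(c1)Oc1ccc(cc1)C=C2
A1 | alternative 1 | macrocyclic 2-alkyl-3-aryloxy-4-methoxy-4-vinylcyclobutenone (racemic), ring C phenol as benzyl ether | C=CC1(OC)C(=O)C2=C1Oc1cccc(c1)CCc1ccc(OCc3ccccc3)c(c1)Oc1ccc(cc1)CC2
A2 | alternative 1 | target with the ring C phenol as benzyl ether | COc1ccc(O)c2c1Oc1cccc(c1)CCc1ccc(OCc3ccccc3)c(c1)Oc1ccc(cc1)CC2
A3 | alternative 2 | open-chain bisphenol with 3,5-dibromo-4-hydroxyphenyl as ring C, 3,5-dichloro-4-hydroxyphenyl as ring D and the ring A phenol as acetate | COc1ccc(OC(C)=O)c(CCc2cc(Cl)c(O)c(Cl)c2)c1Oc1cccc(CCc2cc(Br)c(O)c(Br)c2)c1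
A4 | alternative 2 | halogenated macrocyclic diaryl ether, ring A phenol as acetate | COc1ccc(OC(C)=O)c2c1Oc1cccc(c1)CCc1cc(Br)c(O)c(c1)Oc1c(Cl)cc(cc1Cl)CC2
A5 | alternative 3 | 19-membered macrolactone (ring D benzoate of the ring C phenol), other phenols as methoxymethyl ethers | COc1ccc(OCOC)c2c1Oc1cccc(c1)CCc1ccc(OCOC)c(c1)OC(=O)c1ccc(cc1)CC2
A6 | alternative 3 | bis(methoxymethyl) ether of the target | COc1ccc(OCOC)c2c1Oc1cccc(c1)CCc1ccc(OCOC)c(c1)Oc1ccc(cc1)CC2
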